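The readings are simulated with made-up constants.

**Age share.** The ratio to carry is the mean age of the chains divided by the time allowed. If every living end adds free monomer at one pace, average length (number-average degree of polymerisation) is that pace times mean age, so at like free monomer the unknown pace cancels between two flasks.

common to all: impurity 6.7 mM
- ash: free monomer 1 M; initiator 5.9 mM; run made earlier
- cedar: free monomer 1 M; initiator 26 mM; run made earlier
- spring: free monomer 1.0 M; initiator 18 mM; time 8.0 h
- dawn: free monomer 1.0 M; initiator 5.0 mM; time 8.0 h

| run | time / h | monomer in chains / % |
|---|---|---|
| ash | 1.00 | 0.3 |
| ash | 2.50 | 0 |
| ash | 3.00 | 0 |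
| ash | 5.00 | 1.2 |
| ash | 6.00 | 1.9 |
| cedar | 0.500 | 0.7 |
| cedar | 1.33 | 2.8 |
| cedar | 2.50 | 5.4 |
| cedar | 4.00 | 9.7 |
| cedar | 6.00 | 15.0 |

(scatter of a reading: 0.5 percentage points)

- which of the two ends with the longer chains by the average number of monomer units in a chain (chains begun, living or dead) ("neither" if they lie within 10 %) (spring / dawn / neither)
- average number of monomer units in a chain (chains begun, living or dead) at the end, spring
- average number of monomer units in a chain (chains begun, living or dead) at the end, dawn

- the average divides the monomer in chains by the number of chains begun, living and dead together
- what was read earlier has a scatter of 0.5 percentage points, one standard deviation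
- the earlier runs do not show the number of chains; that part of a forecast is a guess

**Two extremes.** If chains all begin at the start, the fraction of the charge in chains grows in step with time, a share of 1. If they begin evenly through the run, a time factor of 2 gives a fraction factor of 4, a share of 0.5. Between these, the share is the logarithm of the time factor over the logarithm of the fraction factor.

**Own reckoning.** The cedar readings from 2.50 h to 6.00 h give 0.857 for this age share, the mean age of the chains over the time allowed, with the scatter of its readings. Spring, like cedar, holds initiator above impurity, so it takes that share. Dawn holds less initiator than impurity, so it is placed at the first extreme. Dawn should therefore be longer by a factor near 1.17, and the extremes cap that factor at 2.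

**The forecast.** It names dawn, with 20 for spring and 50 for dawn: “Dawn therefore comes out about 2.5 times longer.” Its gap is wider than the reckoning here.

**The flasks.** Dawn wins, dawn, with 77.3 against 53.4 for spring.

    free monomer + living end → monomer in chains + living end, rate k1*[living end]*[free monomer] (k = 9.70 M⁻¹ h⁻¹)
    initiator + impurity → spent initiator B (k = 3400 M⁻¹ h⁻¹)
    free monomer + initiator → living end + monomer in chains (k = 0.180 M⁻¹ h⁻¹)
    2 initiator → spent initiator A (k = 46.0 M⁻¹ h⁻¹)

**The gap.** The initiator charge is the main reason for the gap, since dawn stands at 77.3 and, with that difference in charge taken away, at 53.4. Dawn has 0 % initiator left at 4.00 h, so it is the limiting reagent there, and its fractions in chains give a share of 1.00. Spring still holds 7.77 % at that time, and its fractions give 0.764, below the 0.857 taken from cedar.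

**Richer neighbour.** A neighbour flask is dawn with 1.7 M free monomer. With dawn's age share and a pace of 16.5 h⁻¹, its chains should reach about 132 monomer units on average in 8.0 h, and the computed length is 131.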